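**Plan**
- The depside ester bond between the ring A carbonyl carbon and the C4' oxygen of ring B is cut first, giving a 2,4-dihydroxy-6-pentylbenzoic and a 2,4-dihydroxy-6-propylbenzoic acid.
- In ring B the adjacent C6'–propyl and C1'–CO2H bonds are cut together. C1' lies between C6' and the oxygen-bearing C2', the pattern a 3-alkoxyaryne gives when a Grignard reagent adds and CO2 traps the ortho-alkoxy arylmagnesium.
- In ring A only the C1–carboxyl bond is cut, back to olivetol, which already carries the pentyl chain and both oxygens.
- Forward: 3,5-bis(benzyloxy)phenol is iodinated and triflated, then n-PrMgBr/CO2 gives the ring B acid. Olivetol is benzylated, formylated and oxidised to the ring A acid. The ring B acid is debenzylated and re-esterified at the carboxyl, its C4' hydroxyl is acylated, and hydrogenolysis releases the target.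
- Both benzene rings are bought, no ring is formed, and the target has no stereocentre, so no stereocontrol is needed.

Key step: step 3

Assumption: 3,5-bis(benzyloxy)phenol, olivetol and a THF solution of n-propylmagnesium bromide are purchased; the Grignard reagent itself carries out the iodine–magnesium exchange, so no second organomagnesium species is present in the key step.

Step 1
Reactants: 1 3,5-bis(benzyloxy)phenol
Product: 2 3,5-bis(benzyloxy)-2-iodophenol
Conditions: N-iodosuccinimide (1.0 equiv), CH2Cl2, −78 → −20 °C, dark
Reagents that add atoms: N-iodosuccinimide, O=C1CCC(=O)N1I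
Why: Electrophilic aromatic iodination of a phloroglucinol-type phenol should occur at one of the two equivalent positions ortho to the free hydroxyl rather than at the carbon crowded by two benzyloxy groups, and one equivalent of reagent at low temperature limits di-iodination.

Step 2
Reactants: 2 3,5-bis(benzyloxy)-2-iodophenol
Product: 3 3,5-bis(benzyloxy)-2-iodophenyl trifluoromethanesulfonate
Conditions: Tf2O (1.2 equiv), pyridine, CH2Cl2, 0 °C
Reagents that add atoms: trifluoromethanesulfonic anhydride, O=S(=O)(OS(=O)(=O)C(F)(F)F)C(F)(F)F
Why: O-Sulfonylation of a phenol with triflic anhydride and pyridine is routine and leaves the aryl iodide and the benzyl ethers untouched.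

Step 3
Reactants: 3 3,5-bis(benzyloxy)-2-iodophenyl trifluoromethanesulfonate; 4 n-propylmagnesium bromide; 5 carbon dioxide
Product: 9 2,4-bis(benzyloxy)-6-propylbenzoic acid, via 2-magnesiated aryl triflate 6 (not isolated), via 3,5-bis(benzyloxy)benzyne 7 (not isolated), via arylmagnesium bromide 8 (not isolated)
Conditions: n-PrMgBr (3.0 equiv), LiCl (3.0 equiv), THF, −78 → 0 °C; CO2 (g), 0 °C → rt; then 1 M HCl
Reagents that add atoms: n-propylmagnesium bromide, CCC[Mg]Br; carbon dioxide, O=C=O
Why: n-PrMgBr first exchanges the iodine at the future C1', a carbon flanked by the triflate and a benzyloxy group, and the ortho-magnesiated triflate 6 loses Mg(OTf)Br to give aryne 7 across C1'–C6'. A second equivalent of n-PrMgBr adds to the strained triple bond and CO2 carboxylates arylmagnesium 8, which is the established carbomagnesiation of 3-alkoxyarynes generated from 2-iodoaryl sulfonates followed by electrophilic trapping. No ring is closed and no stereocentre is formed. The selectivity needed is regiochemical: the C2' benzyloxy group beside the triple bond distorts and polarises the aryne so that propyl enters at the distal carbon C6' and magnesium ends up at C1', where the adjacent C–O bond stabilises the carbanion inductively, and the more remote C4' benzyloxy group is too weak a director to reverse this. Using one Grignard reagent for both exchange and addition excludes transfer of a foreign alkyl group, and its excess should outpace attack of 8 on further aryne.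

Step 4
Reactants: 9 2,4-bis(benzyloxy)-6-propylbenzoic acid
Product: 10 2,4-dihydroxy-6-propylbenzoic acid
Conditions: H2 (1 atm), 10% Pd/C, EtOAc, rt
Reagents that add atoms: none
Why: Hydrogenolysis of aryl benzyl ethers over palladium on carbon at room temperature frees both phenols, leaves the carboxylic acid alone and avoids heating that could decarboxylate the β-resorcylic acid.

Step 5
Reactants: 10 2,4-dihydroxy-6-propylbenzoic acid
Product: 11 benzyl 2,4-dihydroxy-6-propylbenzoate
Conditions: BnBr (1.05 equiv), KHCO3 (1.1 equiv), DMF, rt
Reagents that add atoms: benzyl bromide, BrCc1ccccc1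
Why: KHCO3 deprotonates only the carboxylic acid, so SN2 alkylation of the carboxylate by benzyl bromide should give the ester and leave both phenols free.

Step 6
Reactants: 12 olivetol (5-pentylbenzene-1,3-diol)
Product: 13 1,3-bis(benzyloxy)-5-pentylbenzene
Conditions: BnBr (2.2 equiv), K2CO3 (2.5 equiv), DMF, 60 °C
Reagents that add atoms: benzyl bromide, BrCc1ccccc1
Why: Williamson etherification of both phenoxides with benzyl bromide under carbonate conditions is standard for resorcinols and gives a protecting group that the last step removes together with the others.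

Step 7
Reactants: 13 1,3-bis(benzyloxy)-5-pentylbenzene
Product: 15 2,4-bis(benzyloxy)-6-pentylbenzaldehyde, via aryl iminium chloride 14 (not isolated)
Conditions: POCl3 (1.5 equiv), DMF, 0 → 70 °C; then ice-water, rt
Reagents that add atoms: N,N-dimethylformamide, CN(C)C=O; water, O
Why: Vilsmeier–Haack formylation of a 3,5-dialkoxyalkylbenzene should occur at the carbon ortho to one benzyloxy group and para to the other (next to the pentyl chain) rather than at the more hindered carbon between the two ethers, and the iminium salt 14 is hydrolysed to the aldehyde on aqueous work-up.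

Step 8
Reactants: 15 2,4-bis(benzyloxy)-6-pentylbenzaldehyde
Product: 16 2,4-bis(benzyloxy)-6-pentylbenzoic acid
Conditions: NaClO2, NaH2PO4, 2-methyl-2-butene (excess), t-BuOH/THF/H2O, 0 °C → rt
Reagents that add atoms: sodium chlorite, [Na+].[O-]Cl=O
Why: Pinnick oxidation converts the hindered aromatic aldehyde into the acid under mild buffered conditions, with 2-methyl-2-butene scavenging the hypochlorous acid that would otherwise chlorinate the electron-rich ring.

Step 9
Reactants: 16 2,4-bis(benzyloxy)-6-pentylbenzoic acid; 11 benzyl 2,4-dihydroxy-6-propylbenzoate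
Product: 18 benzyl 4-{[2,4-bis(benzyloxy)-6-pentylbenzoyl]oxy}-2-hydroxy-6-propylbenzoate, via mixed trifluoroacetic anhydride 17 (not isolated)
Conditions: (CF3CO)2O (3 equiv), toluene, 0 °C → rt
Reagents that add atoms: none
Why: Depside esterification through a mixed trifluoroacetic anhydride is the standard way to activate a hindered, electron-rich benzoic acid, and acylation should occur at the C4' hydroxyl because the C2' hydroxyl is locked in a hydrogen bond to the neighbouring ester carbonyl.

Step 10
Reactants: 18 benzyl 4-{[2,4-bis(benzyloxy)-6-pentylbenzoyl]oxy}-2-hydroxy-6-propylbenzoate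
Product: 19 4-[(2,4-dihydroxy-6-pentylbenzoyl)oxy]-2-hydroxy-6-propylbenzoic acid
Conditions: H2 (1 atm), 10% Pd/C, EtOAc, rt
Reagents that add atoms: none
Why: Neutral hydrogenolysis over palladium on carbon should remove the two benzyl ethers and the benzyl ester in one operation and leave the aryl ester link of the depside intact.

**Compound list**
1 | 3,5-bis(benzyloxy)phenol | Oc1cc(OCc2ccccc2)cc(OCc2ccccc2)c1 | starting material
2 | 3,5-bis(benzyloxy)-2-iodophenol | Oc1cc(OCc2ccccc2)cc(OCc2ccccc2)c1I | intermediate
3 | 3,5-bis(benzyloxy)-2-iodophenyl trifluoromethanesulfonate | O=S(=O)(Oc1cc(OCc2ccccc2)cc(OCc2ccccc2)c1I)C(F)(F)F | intermediate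
4 | n-propylmagnesium bromide | CCC[Mg]Br | starting material
5 | carbon dioxide | O=C=O | starting material
6 | [2,4-bis(benzyloxy)-6-(trifluoromethanesulfonyloxy)phenyl]magnesium bromide | O=S(=O)(Oc1cc(OCc2ccccc2)cc(OCc2ccccc2)c1[Mg]Br)C(F)(F)F | intermediate
7 | 3,5-bis(benzyloxy)benzyne | C1#CC(OCc2ccccc2)=CC(OCc2ccccc2)=C1 | intermediate
8 | [2,4-bis(benzyloxy)-6-propylphenyl]magnesium bromide | CCCc1cc(OCc2ccccc2)cc(OCc2ccccc2)c1[Mg]Br | intermediate
9 | 2,4-bis(benzyloxy)-6-propylbenzoic acid | CCCc1cc(OCc2ccccc2)cc(OCc2ccccc2)c1C(=O)O | intermediate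
10 | 2,4-dihydroxy-6-propylbenzoic acid | CCCc1cc(O)cc(O)c1C(=O)O | intermediate
11 | benzyl 2,4-dihydroxy-6-propylbenzoate | CCCc1cc(O)cc(O)c1C(=O)OCc1ccccc1 | intermediate
12 | olivetol (5-pentylbenzene-1,3-diol) | CCCCCc1cc(O)cc(O)c1 | starting material
13 | 1,3-bis(benzyloxy)-5-pentylbenzene | CCCCCc1cc(OCc2ccccc2)cc(OCc2ccccc2)c1 | intermediate
14 | N-[2,4-bis(benzyloxy)-6-pentylbenzylidene]-N-methylmethanaminium chloride | CCCCCc1cc(OCc2ccccc2)cc(OCc2ccccc2)c1C=[N+](C)C.[Cl-] | intermediate
15 | 2,4-bis(benzyloxy)-6-pentylbenzaldehyde | CCCCCc1cc(OCc2ccccc2)cc(OCc2ccccc2)c1C=O | intermediate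
16 | 2,4-bis(benzyloxy)-6-pentylbenzoic acid | CCCCCc1cc(OCc2ccccc2)cc(OCc2ccccc2)c1C(=O)O | intermediate
17 | 2,4-bis(benzyloxy)-6-pentylbenzoic trifluoroacetic anhydride | CCCCCc1cc(OCc2ccccc2)cc(OCc2ccccc2)c1C(=O)OC(=O)C(F)(F)F | intermediate
18 | benzyl 4-{[2,4-bis(benzyloxy)-6-pentylbenzoyl]oxy}-2-hydroxy-6-propylbenzoate | CCCCCc1cc(OCc2ccccc2)cc(OCc2ccccc2)c1C(=O)Oc1cc(O)c(C(=O)OCc2ccccc2)c(CCC)c1 | intermediate
19 | 4-[(2,4-dihydroxy-6-pentylbenzoyl)oxy]-2-hydroxy-6-propylbenzoic acid | CCCCCc1cc(O)cc(O)c1C(=O)Oc1cc(O)c(C(=O)O)c(CCC)c1 | target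

**Step count**
Total: 10 steps. Longest linear sequence: 7 steps (steps 1, 2, 3, 4, 5, 9, 10); the ring A branch (steps 6, 7, 8) joins at step 9.

**Steps most likely to fail**

Step 3. The exchange–elimination–addition cascade may be diverted: the Grignard reagent may attack the triflate sulfur, transfer hydride to the aryne, or the aryne may oligomerise, so that little propyl is transferred. The fallback makes the two C–C bonds one at a time instead of across an aryne. Setting out from 1, triflation (Tf2O, pyridine, CH2Cl2) would give 3,5-bis(benzyloxy)phenyl trifluoromethanesulfonate F1. Kumada–Corriu coupling of this with 4 under PdCl2(dppf) catalysis in THF would give 1,3-bis(benzyloxy)-5-propylbenzene F2. Vilsmeier–Haack formylation (POCl3, DMF), which goes para to one benzyloxy group and ortho to the other, would give 2,4-bis(benzyloxy)-6-propylbenzaldehyde F3. Pinnick oxidation (NaClO2, NaH2PO4, 2-methyl-2-butene, t-BuOH/H2O) brings the sequence back to the route at 9.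

Step 1. Positional control may be poor, with iodination at the carbon between the two benzyloxy groups (para to the hydroxyl), or the very electron-rich ring may be iodinated twice. The fallback replaces electrophilic substitution by directed ortho-metalation. Setting out from 1, carbamoylation (ClCONEt2, K2CO3, MeCN, reflux) would give 3,5-bis(benzyloxy)phenyl N,N-diethylcarbamate F4. Lithiation between the carbamate and a benzyloxy group (s-BuLi, TMEDA, THF, −78 °C) followed by an I2 quench would give 3,5-bis(benzyloxy)-2-iodophenyl N,N-diethylcarbamate F5. Hydrolysis of the carbamate (KOH, EtOH/H2O, reflux) returns to the route at 2.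

Step 9. Under the acidic mixed-anhydride conditions the hindered acyl group may be transferred slowly, so that trifluoroacetylation of the phenol or acylation of the chelated C2' hydroxyl competes. The fallback separates activation from coupling and runs the acylation on a phenoxide under basic conditions. Setting out from 16, oxalyl chloride with catalytic DMF in CH2Cl2 (0 °C → rt) would give 2,4-bis(benzyloxy)-6-pentylbenzoyl chloride F6. Adding this to 11 and K2CO3 in acetone, where the more acidic, unchelated C4' hydroxyl is deprotonated first, should give the depside ester and returns to the route at 18.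

**Further compounds**
F1 | step 3 | 3,5-bis(benzyloxy)phenyl trifluoromethanesulfonate | O=S(=O)(Oc1cc(OCc2ccccc2)cc(OCc2ccccc2)c1)C(F)(F)F
F2 | step 3 | 1,3-bis(benzyloxy)-5-propylbenzene | CCCc1cc(OCc2ccccc2)cc(OCc2ccccc2)c1
F3 | step 3 | 2,4-bis(benzyloxy)-6-propylbenzaldehyde | CCCc1cc(OCc2ccccc2)cc(OCc2ccccc2)c1C=O
F4 | step 1 | 3,5-bis(benzyloxy)phenyl N,N-diethylcarbamate | CCN(CC)C(=O)Oc1cc(OCc2ccccc2)cc(OCc2ccccc2)c1
F5 | step 1 | 3,5-bis(benzyloxy)-2-iodophenyl N,N-diethylcarbamate | CCN(CC)C(=O)Oc1cc(OCc2ccccc2)cc(OCc2ccccc2)c1I
F6 | step 9 | 2,4-bis(benzyloxy)-6-pentylbenzoyl chloride | CCCCCc1cc(OCc2ccccc2)cc(OCc2ccccc2)c1C(Cl)=O
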